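**Plan**

- Numbering used: C1 benzoyl bridgehead, C2/C4 ketones around C3, C5 geranyl bridgehead, C6 CH2, C7 cage CH, C8 ring CMe2, C9 bridging ketone.
- Retrosynthetic cuts: the side-chain O–OH; then the dioxepane O–CH bond together with the C3–CH bond of the two-carbon C3/C7 bridge (one aerobic radical cascade); then C8–C1 and the C7–CH2 bond to the second C5 unit (one enzymatic cation cascade); then C5–geranyl; then the two aryl–prenyl bonds.
- Forward ring order: benzophenone ring → dearomatised cyclohexadienone → ring B of the bicyclo[3.3.1]nonane → seven-membered carbocycle of the homoadamantane → 1,2-dioxepane.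
- Enabling feature: C6, C7 and C8 form one prenyl unit on the geranyl-bearing carbon, and the CH2 running from C7 toward the dioxepane is C1 of a second dimethylallyl unit. Alkylating that prenyl alkene at its CH creates a C8 cation within reach of the benzoyl-bearing carbon, which closes ring B.
- Stereochemistry: C5 from resolution of the racemic dearomatised triketone; C1 and C7 from the enzymatic bicyclisation; C3, the ring-fusion CH and the peroxy CH from the cage during the radical cascade.

Key step: step 4

Assumption: 6, 7 and 9 are written as one enol tautomer of an equilibrating set (CIP labels refer to the tautomer drawn), 8 is written as the free acid, and a recombinant UbiA-type prenyltransferase from a homoadamantane-producing Hypericum species is taken to be obtainable by expression in yeast.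

**Step 1**
Reactants: 1 2,4,6-trihydroxybenzophenone; 2 prenyl bromide
Product: 4 3,5-diprenyl-2,4,6-trihydroxybenzophenone (clusiaphenone B), via 3-prenyl-2,4,6-trihydroxybenzophenone 3 (not isolated)
Conditions: 2 (2.1 equiv), 5% aq KOH, 0 °C; then aq HCl
Reagents that add atoms: none
Why: C-alkylation of the phloroglucinol phenolate in water, where hydrogen bonding to the oxyanions steers the allylic bromide to the two free ring carbons; this is the known direct route to clusiaphenone B, two equivalents should stop at the aromatic bis-adduct, and no stereocentre is formed.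

**Step 2**
Reactants: 4 clusiaphenone B; 5 geranyl bromide
Product: 6 rac-4-benzoyl-6-geranyl-3,5-dihydroxy-2,6-diprenylcyclohexa-2,4-dien-1-one
Conditions: NaOMe (2.2 equiv), MeOH, 0 °C; 5 (1.1 equiv), 0 °C → rt; then aq HCl
Reagents that add atoms: none
Why: Dearomatising C-alkylation of an acylphloroglucinol (the reaction that converts deoxy hop acids into lupulones): the anion should react at a prenyl-bearing carbon between two oxygens and not at the benzoyl-bearing carbon, whose charge is drawn into the aroyl group; the two prenylated carbons are symmetry-equivalent, so one constitution results, and the new quaternary centre forms as a racemate.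

**Step 3**
Reactants: 6 rac-4-benzoyl-6-geranyl-3,5-dihydroxy-2,6-diprenylcyclohexa-2,4-dien-1-one
Product: 7 (6S)-4-benzoyl-6-geranyl-3,5-dihydroxy-2,6-diprenylcyclohexa-2,4-dien-1-one
Conditions: preparative chiral SFC, amylose tris(3,5-dimethylphenylcarbamate) phase, CO2/MeOH (0.1% HCO2H)
Reagents that add atoms: none
Why: Enantiomer separation on a polysaccharide chiral stationary phase, routine for dearomatised prenylated acylphloroglucinols; the all-carbon quaternary centre cannot racemise by enolisation, and the (S) antipode would be identified by comparing its ECD spectrum with a calculated one.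

**Step 4**
Reactants: 7 (6S)-4-benzoyl-6-geranyl-3,5-dihydroxy-2,6-diprenylcyclohexa-2,4-dien-1-one; 8 dimethylallyl diphosphate
Product: 9 (1S,5S,7S)-1-benzoyl-5-geranyl-4-hydroxy-8,8-dimethyl-3,7-diprenylbicyclo[3.3.1]non-3-ene-2,9-dione (7-prenyl endo, directed toward C3)
Conditions: UbiA-type prenyltransferase (recombinant, yeast microsomes), 8 (2 equiv, NH4+ salt), MgCl2, Tris·HCl pH 7.5, 5% DMSO, 30 °C
Reagents that add atoms: none
Why: Proposed new method: Mg2+-assisted ionisation of 8 in the active site should give a dimethylallyl cation whose C1 is attacked by the CH terminus of the prenyl group on the geranyl-bearing carbon of 7, and the tertiary C8 cation so formed is captured by the benzoyl-bearing enol carbon, two C–C bonds in one event; the closest known reaction is the UbiA-type prenyltransferase step of hyperforin biosynthesis that prenylates and cyclises a dearomatised acylphloroglucinol to the bicyclo[3.3.1]nonane core, which has not been shown for a benzoyl geranyl substrate or with endo delivery. Ring B (C1–C9–C5–C6–C7–C8) closes by a six-membered cation–enol C-alkylation, 6-endo with respect to the original prenyl alkene because both of its carbons end up in the ring. C1 is dictated by C5, since the one-carbon C9 bridge can only span the ring cis. C7 is set by the enzyme: anti addition of the two carbon partners across the alkene through a boat-shaped ring B, with the prenyl group folded under the trione ring, places the incoming unit endo. The step needs site selectivity among four trisubstituted alkenes, C- over O-capture, capture at C1 and not at the prenylated C3, and acceptance of the (S) substrate; the substrate supplies only its natural shape (Mg-binding triketone enolate, lipophilic geranyl tail, prenyl group next to the benzoyl enol) and the active site must do the rest, which is why the enzyme is taken from a homoadamantane-producing Hypericum species.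

**Step 5**
Reactants: 9 (1S,5S,7S)-1-benzoyl-5-geranyl-4-hydroxy-8,8-dimethyl-3,7-diprenylbicyclo[3.3.1]non-3-ene-2,9-dione
Product: 10 tertiary hydroperoxide of the target (OOH in place of the side-chain OH, cage and dioxepane as in 11)
Conditions: Mn(OAc)3·2H2O (20 mol%), O2 (1 atm), AcOH, 23 °C
Reagents that add atoms: dioxygen, O=O
Why: Proposed new method: Mn(III) should oxidise the C3 enol to the tricarbonyl-stabilised C3 radical, which adds 7-exo-trig to the CH terminus of the endo C7 prenyl group held beneath it (closing the homoadamantane), the tertiary radical takes up O2, the peroxyl radical adds 7-exo-trig to the CH terminus of the C3 prenyl group (closing the 1,2-dioxepane), and the second tertiary radical takes up O2 and is reduced by Mn(II) to the hydroperoxide with return of Mn(III); the closest known reaction types are the Mn(III)-catalysed aerobic peroxycyclisation of 1,3-dicarbonyls with alkenes to 1,2-dioxan-3-ols and Mn(III) oxidative radical cyclisations of acylphloroglucinol-derived enols, neither shown for two consecutive 7-exo closures; C3 is fixed by the cage, the ring-fusion CH because the CMe2 end of the endo prenyl group lies over C6 and away from the C8 methyls, and the peroxy CH by a chair-like closure that should place the CMe2 radical pseudo-equatorial with its H cis to the ring-fusion H.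

**Step 6**
Reactants: 10 tertiary hydroperoxide of the target
Product: 11 CNP0148771.1
Conditions: PPh3 (1.05 equiv), CH2Cl2, 0 °C
Reagents that add atoms: none
Why: Phosphine reduction of a hydroperoxide: PPh3 attacks the terminal, unhindered OOH oxygen far faster than the hindered dialkyl peroxide of the dioxepane, so only the hydroperoxide should be reduced at 0 °C and no stereocentre is touched.

**Compound list**

1 | 2,4,6-trihydroxybenzophenone | O=C(c1ccccc1)c1c(O)cc(O)cc1O | starting material
2 | prenyl bromide (1-bromo-3-methylbut-2-ene) | CC(C)=CCBr | starting material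
3 | 3-prenyl-2,4,6-trihydroxybenzophenone | CC(C)=CCc1c(O)cc(O)c(C(=O)c2ccccc2)c1O | intermediate
4 | 3,5-diprenyl-2,4,6-trihydroxybenzophenone (clusiaphenone B) | CC(C)=CCc1c(O)c(CC=C(C)C)c(O)c(C(=O)c2ccccc2)c1O | intermediate
5 | geranyl bromide ((2E)-1-bromo-3,7-dimethylocta-2,6-diene) | CC(C)=CCC/C(C)=C/CBr | starting material
6 | rac-4-benzoyl-6-geranyl-3,5-dihydroxy-2,6-diprenylcyclohexa-2,4-dien-1-one | CC(C)=CCC/C(C)=C/CC1(CC=C(C)C)C(=O)C(CC=C(C)C)=C(O)C(C(=O)c2ccccc2)=C1O | intermediate
7 | (6S)-4-benzoyl-6-geranyl-3,5-dihydroxy-2,6-diprenylcyclohexa-2,4-dien-1-one | CC(C)=CCC/C(C)=C/C[C@]1(CC=C(C)C)C(=O)C(CC=C(C)C)=C(O)C(C(=O)c2ccccc2)=C1O | intermediate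
8 | dimethylallyl diphosphate | CC(C)=CCOP(=O)(O)OP(=O)(O)O | starting material
9 | (1S,5S,7S)-1-benzoyl-5-geranyl-4-hydroxy-8,8-dimethyl-3,7-diprenylbicyclo[3.3.1]non-3-ene-2,9-dione, 7-prenyl endo (toward C3) | CC(C)=CCC/C(C)=C/C[C@]12C[C@H](CC=C(C)C)C(C)(C)[C@@](C(=O)c3ccccc3)(C2=O)C(=O)C(CC=C(C)C)=C1O | intermediate
10 | hydroperoxide of 11: 1-benzoyl-5-geranyl homoadamantane-2,4,9-trione fused at C3 and the bridge CH to the 1,2-dioxepane, with a 2-hydroperoxypropan-2-yl group on the peroxy CH; configuration as in 11 | CC(C)=CCC/C(C)=C/C[C@]12C[C@@H]3C[C@@H]4C(C)(C)OO[C@H](C(C)(C)OO)C[C@@]4(C1=O)C(=O)[C@](C(=O)c1ccccc1)(C2=O)C3(C)C | intermediate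
11 | CNP0148771.1: 1-benzoyl-5-geranyl-8,8-dimethyl bicyclo[3.3.1]nonane-2,4,9-trione with C3 and C7 tied by a CH2–CH bridge (homoadamantane); C3 and the bridge CH belong to a fused 1,2-dioxepane (bridge CH–CMe2–O–O–CH–CH2–C3) whose peroxy CH carries a 2-hydroxypropan-2-yl group; peroxide-bound CMe2 on the C5/C6 side, ring-fusion H and peroxy-CH H cis | CC(C)=CCC/C(C)=C/C[C@]12C[C@@H]3C[C@@H]4C(C)(C)OO[C@H](C(C)(C)O)C[C@@]4(C1=O)C(=O)[C@](C(=O)c1ccccc1)(C2=O)C3(C)C | target

**Totals**

Total step count: 6. Longest linear sequence: 6 steps (1 → 11).

**Steps most likely to fail**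

Step 4. The enzyme may not turn over a benzoyl, geranyl-substituted substrate, the C8 cation may be quenched on oxygen or at C3, or the new side chain may be delivered exo. The fallback uses known chemistry, sets out from 1 and rejoins the route at 9; it moves the intermolecular C–C bond into a chiral-pool electrophile and keeps only the cation–enol closure. C-Geranylation of 1 with 5 (aq KOH, 0 °C) would give 3-geranyl-2,4,6-trihydroxybenzophenone F1, and C-prenylation with 2 under the same conditions 3-geranyl-5-prenyl-2,4,6-trihydroxybenzophenone F2. Commercial (R)-lavandulol would be converted by Appel iodination (I2, PPh3, imidazole) into (R)-lavandulyl iodide F3, which alkylates the sodium salt of F2 (NaH, THF/DMF) at the geranyl-bearing carbon. Chromatography would remove the epimer at the new quaternary carbon and the isomer alkylated at the prenylated carbon, leaving the dearomatised geranyl lavandulyl triketone F4. Formic acid at room temperature should then protonate the 1,1-disubstituted isopropenyl alkene to the same C8 cation, and a Brønsted-acid cation–enol cyclisation of the kind known from biomimetic bicyclo[3.3.1]nonane syntheses closes C8–C1 to give 9. In this variant C7 comes from the lavandulyl stereocentre.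

Step 5. Oxygen may be captured at C3 before the first ring closes, the first peroxyl radical may be reduced before it reaches the C3 prenyl group, or facial selectivity at the peroxy CH may be poor. The fallback runs in known stages, sets out from 9 and rejoins at 10. Mn(OAc)3/Cu(OAc)2 in degassed AcOH would carry out the oxidative radical cyclisation without oxygen, Cu(II) oxidising the tertiary radical to an alkene, to give the isopropenyl homoadamantane trione F5. Mukaiyama–Isayama peroxidation (Co(thd)2, O2, Et3SiH, DCE) should then engage the isopropenyl group as the only 1,1-disubstituted alkene; the tertiary peroxyl radical closes onto the C3 prenyl group, as in the known cobalt peroxidation of dienes to cyclic peroxides, and the second oxygenation ends as the triethylsilyl peroxide F6. HCl in MeOH would remove the silyl group to give 10.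

Step 2. O-alkylation, methanolysis of the bromide and a second alkylation may outrun C-geranylation at the hindered ring carbon. The fallback sets out from 4 and rejoins at 6: Tsuji–Trost allylation with geranyl acetate, Pd(PPh3)4 and K2CO3 in THF. The soft π-geranyl palladium electrophile should pair with the ring carbon of the phenolate, and the PPh3 ligand favours the linear E isomer. This fallback makes no compound outside the list (F0).

**Further compounds**

F1 | step 4 | 3-geranyl-2,4,6-trihydroxybenzophenone | O=C(c1ccccc1)c1c(O)cc(O)c(C/C=C(\C)CCC=C(C)C)c1O
F2 | step 4 | 3-geranyl-5-prenyl-2,4,6-trihydroxybenzophenone | O=C(c1ccccc1)c1c(O)c(CC=C(C)C)c(O)c(C/C=C(\C)CCC=C(C)C)c1O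
F3 | step 4 | (R)-lavandulyl iodide | IC[C@H](CC=C(C)C)C(C)=C
F4 | step 4 | dearomatised geranyl lavandulyl triketone (4-benzoyl-6-geranyl-3,5-dihydroxy-6-lavandulyl-2-prenylcyclohexa-2,4-dien-1-one, quaternary carbon as in 7) | CC(C)=CCC/C(C)=C/C[C@]1(C[C@H](CC=C(C)C)C(C)=C)C(=O)C(CC=C(C)C)=C(O)C(C(=O)c2ccccc2)=C1O
F5 | step 5 | isopropenyl homoadamantane trione (C3–CH bridge closed, isopropenyl on the bridge CH, prenyl on C3) | CC(C)=CCC/C(C)=C/C[C@]12C[C@@H]3C[C@H](C(C)=C)[C@](CC=C(C)C)(C1=O)C(=O)[C@](C(=O)c1ccccc1)(C2=O)C3(C)C
F6 | step 5 | triethylsilyl peroxide of 10 | CC(C)=CCC/C(C)=C/C[C@]12C[C@@H]3C[C@@H]4C(C)(C)OO[C@H](C(C)(C)OO[Si](CC)(CC)CC)C[C@@]4(C1=O)C(=O)[C@](C(=O)c1ccccc1)(C2=O)C3(C)C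
F0 | step 2 | none | none
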